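Ring C is closed last, at O1–C8a. O5 and O8 are para to each other on ring A, so that ring is handled as a latent 5,8-quinone. In it C8a, next to the C4 acyl group on C4a, is β to both C5=O and C4=O. The precursor is an open-chain 2,5-dihydroxy-4-(SEM-oxy)phenyl 1,3-diketone with OSEM on C3 and the 4-prenyloxyphenyl ring on C2. Anodic oxidation unmasks the acylquinone. The C2 enol oxygen then adds to C8a, which forms the pyranone ring and returns ring A as the 5,8-quinol in one operation. The diketone comes from an aldol union of two protected commercial fragments. Selective 8-O-methylation and fluoride deprotection finish the synthesis.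

Key step: step 8

Assumption: the target has no stereocentre and no stereogenic double bond, so it is achiral and there is no enantiomer to select; the sp3 centres in the aldol adduct and the open-chain diketones are transient, are carried as mixtures and are erased on ring closure.

Design notes:
- SEM = CH2OCH2CH2SiMe3, TBS = SiMe2tBu, prenyl = 3-methylbut-2-enyl. Flavone numbering is used for the open-chain compounds as well.
- The electrolysis substrate is stored as its bis-silyl ether and unmasked only just before use, because a free 5-OH beside a 1,3-diketone can close ring C the wrong way.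
- A hindered pyridine buffer is supplied because 2-alkoxy-1,3-diketones sit mainly in the diketo form.
- The electrolysis is taken deliberately through to the flavone-5,8-quinone before reduction, because the quinol should be no harder to oxidise than the substrate.

Step 1
Reactants: 1 2,4'-dihydroxyacetophenone [2-hydroxy-1-(4-hydroxyphenyl)ethanone]; 2 prenyl bromide (1-bromo-3-methylbut-2-ene)
Product: 3 2-hydroxy-1-[4-(3-methylbut-2-enyloxy)phenyl]ethanone
Conditions: K2CO3 (1.1 equiv), acetone, 40 °C
Reagents that add atoms: none
Why: Williamson ether synthesis: carbonate ionises only the phenol, which is many pKa units more acidic than the primary ketol hydroxyl, and the phenoxide displaces bromide at the primary allylic carbon (SN2) to give the O-prenyl ether.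

Step 2
Reactants: 3 2-hydroxy-1-[4-(3-methylbut-2-enyloxy)phenyl]ethanone
Product: 4 1-[4-(3-methylbut-2-enyloxy)phenyl]-2-(SEM-oxy)ethanone
Conditions: SEMCl, iPr2NEt, cat. Bu4NI, CH2Cl2, 0 °C to rt
Reagents that add atoms: SEMCl [2-(trimethylsilyl)ethoxymethyl chloride], ClCOCC[Si](C)(C)C
Why: Standard SEM acetal formation, in which the primary alcohol is O-alkylated by a highly reactive chloromethyl ether under a hindered amine base that is too mild to enolise the ketol or disturb the prenyl ether.

Step 3
Reactants: 5 2,4,5-trihydroxybenzaldehyde
Product: 6 2,5-dihydroxy-4-(SEM-oxy)benzaldehyde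
Conditions: SEMCl (1.0 equiv, slow addition), iPr2NEt (1.05 equiv), DMF, −20 to 0 °C, Ar
Reagents that add atoms: SEMCl [2-(trimethylsilyl)ethoxymethyl chloride], ClCOCC[Si](C)(C)C
Why: Acidity-controlled Williamson-type mono-alkylation: the 4-OH (para to CHO) is the only hydroxyl appreciably ionised by one equivalent of amine, the 2-OH being held in a hydrogen bond to the carbonyl and the meta 5-OH being the least acidic, in line with the established 4-selective alkylations of 2,4- and 3,4-dihydroxybenzaldehydes.

Step 4
Reactants: 6 2,5-dihydroxy-4-(SEM-oxy)benzaldehyde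
Product: 7 2,5-bis(TBS-oxy)-4-(SEM-oxy)benzaldehyde
Conditions: TBSCl (2.5 equiv), imidazole, DMF, rt
Reagents that add atoms: TBSCl (tert-butyldimethylsilyl chloride), CC(C)(C)[Si](C)(C)Cl
Why: Imidazole-promoted silyl ether formation caps both remaining phenols and should give an air-stable, non-enolisable aldehyde whose aryl silyl ethers can later be removed by cold fluoride without touching SEM.

Step 5
Reactants: 4 1-[4-(3-methylbut-2-enyloxy)phenyl]-2-(SEM-oxy)ethanone; 7 2,5-bis(TBS-oxy)-4-(SEM-oxy)benzaldehyde
Product: 9 3-[2,5-bis(TBS-oxy)-4-(SEM-oxy)phenyl]-3-hydroxy-1-(4-prenyloxyphenyl)-2-(SEM-oxy)propan-1-one (racemic syn/anti mixture), via lithium Z-enolate 8 (not isolated)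
Conditions: LiHMDS, THF, −78 °C; then 7, −78 °C; AcOH/THF quench at −78 °C
Reagents that add atoms: none
Why: Crossed lithium-enolate aldol addition of the chelated Z-enolate of the only enolisable partner to a non-enolisable aldehyde; the two new stereocentres are not controlled and need not be, since both are erased in steps 6 and 8, and the cold acidic quench forestalls O-to-O silyl migration and retro-aldol cleavage.

Step 6
Reactants: 9 aldol adduct (syn/anti mixture)
Product: 10 1-[2,5-bis(TBS-oxy)-4-(SEM-oxy)phenyl]-3-(4-prenyloxyphenyl)-2-(SEM-oxy)propane-1,3-dione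
Conditions: IBX (3 equiv), EtOAc, 75 °C
Reagents that add atoms: none
Why: IBX oxidation of a β-hydroxy ketone to the β-diketone, a neutral heterogeneous method that should stop at the diketone and spare the trisubstituted alkene, the aryl silyl ethers and the SEM acetals; the carbinol centre is erased and the remaining C3 centre is configurationally labile and of no consequence.

Step 7
Reactants: 10 bis-TBS diketone
Product: 11 1-[2,5-dihydroxy-4-(SEM-oxy)phenyl]-3-(4-prenyloxyphenyl)-2-(SEM-oxy)propane-1,3-dione
Conditions: TBAF/AcOH (2.2/2.4 equiv), THF, 0 °C, Ar; degassed pH 7 buffer work-up, no chromatography, crude 11 used at once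
Reagents that add atoms: none
Why: Fluoride-induced desilylation: aryl silyl ethers are cleaved within minutes at 0 °C whereas SEM ethers need hot unbuffered fluoride, and the acetic acid buffer keeps the freed phenols protonated so that retro-Claisen cleavage, autoxidation and closure through the 5-OH are all held back.

Step 8
Reactants: 11 1-[2,5-dihydroxy-4-(SEM-oxy)phenyl]-3-(4-prenyloxyphenyl)-2-(SEM-oxy)propane-1,3-dione
Product: 14 5,8-dihydroxy-3,7-bis(SEM-oxy)-4'-prenyloxyflavone, via acylquinone 12 (not isolated), via flavone-5,8-quinone 13 (not isolated)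
Conditions: divided cell (glass frit), RVC anode, Pt cathode, controlled potential ca. 0.1 V past the first anodic wave located by CV (expected +0.5 to +0.8 V vs Ag/AgCl), to ca. 4 F/mol; 5 mM 11, Bu4NBF4 (0.1 M), 2,6-lutidine/2,6-lutidinium BF4 buffer in both compartments, dry MeCN, rt, Ar; then aq Na2S2O4, pH 7 phosphate/EtOAc
Reagents that add atoms: none
Why: Proposed new method: Proton-coupled two-electron oxidation at the anode converts the 2,5-dihydroxyaryl ketone 11 into acylquinone 12, whose C3–H lies between an aroyl and a quinonoyl carbonyl and should therefore be enolised by lutidine; the enol oxygen on C2 then adds to C8a, and loss of the C8a proton rearomatises ring A to quinol 14. Because 14 should be at least as easily oxidised as 11, the electrolysis is carried on to flavone-5,8-quinone 13 (two further electrons, at the anode or by redox exchange with 12), and dithionite then converges all material on 14. The closest known reaction type is anodic hydroquinone or catechol oxidation followed by Michael addition (EC/ECEC sequences), including the enol-oxygen closure onto an electrogenerated quinone that completes benzofuran formation from 1,3-dicarbonyls, together with the known preference of 2-acylquinones to accept nucleophiles at the ring carbon next to the acyl group; its use to close a 4-pyranone ring is what is new. Ring C closes by a 6-endo-trig oxa-Michael addition (equally describable as a 6π oxa-electrocyclisation of the C4-enol tautomer), and no stereocentre is created, the labile C3 centre of 11 and 12 becoming sp2. Site selectivity requires attack at C8a and not at C6 or C7: C8a is β to both C5=O and C4=O and is the only electrophilic alkene carbon of the quinone that the tethered oxygen can reach through a six-membered transition state, C6 is deactivated by the 7-alkoxy donor, and attack through carbon C3 would need a four-membered ring. Chemoselectivity rests on the hydroquinone being oxidised several hundred millivolts before the acyl-deactivated ring B or the prenyl alkene, while the dry, non-nucleophilic, buffered medium denies the acylquinone any external nucleophile and keeps the 5-OH from condensing with C2 before oxidation removes it as a nucleophile.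

Step 9
Reactants: 14 5,8-dihydroxy-3,7-bis(SEM-oxy)-4'-prenyloxyflavone
Product: 15 5-hydroxy-8-methoxy-3,7-bis(SEM-oxy)-4'-prenyloxyflavone
Conditions: MeI (1.1 equiv), K2CO3 (1.2 equiv), degassed acetone, rt to 40 °C, Ar
Reagents that add atoms: MeI (iodomethane), CI
Why: Selective Williamson methylation, the classical partial methylation of 5,8-dihydroxyflavones: the 8-OH is an ordinary phenol whereas the 5-OH is locked in a strong hydrogen bond to C4=O and is not alkylated by one equivalent of MeI with carbonate, and oxygen is excluded to stop base-promoted re-oxidation of the quinol.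

Step 10
Reactants: 15 5-hydroxy-8-methoxy-3,7-bis(SEM-oxy)-4'-prenyloxyflavone
Product: 16 3,5,7-trihydroxy-8-methoxy-4'-prenyloxyflavone
Conditions: TBAF (excess), THF, 60 °C, slow Ar sweep; AcOH quench
Reagents that add atoms: none
Why: Fluoride-induced SEM cleavage: attack on silicon triggers β-elimination (Me3SiF, ethylene) and the hemiacetal anions expel formaldehyde, which is favoured here because the 7- and 3-oxygens are good leaving groups, while the acid-sensitive prenyl ether, the 8-OMe and the chelated 5-OH are inert to fluoride.

Compound list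
1 | 2,4'-dihydroxyacetophenone [2-hydroxy-1-(4-hydroxyphenyl)ethanone] | O=C(CO)c1ccc(O)cc1 | starting material
2 | prenyl bromide (1-bromo-3-methylbut-2-ene) | CC(C)=CCBr | starting material
3 | 2-hydroxy-1-[4-(3-methylbut-2-enyloxy)phenyl]ethanone | O=C(CO)c1ccc(OCC=C(C)C)cc1 | intermediate
4 | 1-[4-(3-methylbut-2-enyloxy)phenyl]-2-(SEM-oxy)ethanone | O=C(COCOCC[Si](C)(C)C)c1ccc(OCC=C(C)C)cc1 | intermediate
5 | 2,4,5-trihydroxybenzaldehyde | O=Cc1cc(O)c(O)cc1O | starting material
6 | 2,5-dihydroxy-4-(SEM-oxy)benzaldehyde | O=Cc1cc(O)c(OCOCC[Si](C)(C)C)cc1O | intermediate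
7 | 2,5-bis(TBS-oxy)-4-(SEM-oxy)benzaldehyde | O=Cc1cc(O[Si](C)(C)C(C)(C)C)c(OCOCC[Si](C)(C)C)cc1O[Si](C)(C)C(C)(C)C | intermediate
8 | lithium (Z)-enolate of 4 (not isolated) | [Li]O/C(=C\OCOCC[Si](C)(C)C)c1ccc(OCC=C(C)C)cc1 | intermediate
9 | 3-[2,5-bis(TBS-oxy)-4-(SEM-oxy)phenyl]-3-hydroxy-1-(4-prenyloxyphenyl)-2-(SEM-oxy)propan-1-one, racemic syn/anti mixture | O=C(c1ccc(OCC=C(C)C)cc1)C(OCOCC[Si](C)(C)C)C(O)c1cc(O[Si](C)(C)C(C)(C)C)c(OCOCC[Si](C)(C)C)cc1O[Si](C)(C)C(C)(C)C | intermediate
10 | 1-[2,5-bis(TBS-oxy)-4-(SEM-oxy)phenyl]-3-(4-prenyloxyphenyl)-2-(SEM-oxy)propane-1,3-dione, racemic and labile at C3 (flavone numbering) | O=C(c1cc(O[Si](C)(C)C(C)(C)C)c(OCOCC[Si](C)(C)C)cc1O[Si](C)(C)C(C)(C)C)C(OCOCC[Si](C)(C)C)C(=O)c1ccc(OCC=C(C)C)cc1 | intermediate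
11 | 1-[2,5-dihydroxy-4-(SEM-oxy)phenyl]-3-(4-prenyloxyphenyl)-2-(SEM-oxy)propane-1,3-dione, racemic and labile at C3 (flavone numbering) | O=C(c1cc(O)c(OCOCC[Si](C)(C)C)cc1O)C(OCOCC[Si](C)(C)C)C(=O)c1ccc(OCC=C(C)C)cc1 | intermediate
12 | 2-[3-oxo-3-(4-prenyloxyphenyl)-2-(SEM-oxy)propanoyl]-5-(SEM-oxy)-1,4-benzoquinone (not isolated) | O=C(C1=CC(=O)C(OCOCC[Si](C)(C)C)=CC1=O)C(OCOCC[Si](C)(C)C)C(=O)c1ccc(OCC=C(C)C)cc1 | intermediate
13 | 2-(4-prenyloxyphenyl)-3,7-bis(SEM-oxy)-4H-chromene-4,5,8-trione, the flavone-5,8-quinone (not isolated) | O=C1C(OCOCC[Si](C)(C)C)=CC(=O)C2=C1OC(c1ccc(OCC=C(C)C)cc1)=C(OCOCC[Si](C)(C)C)C2=O | intermediate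
14 | 5,8-dihydroxy-3,7-bis(SEM-oxy)-4'-prenyloxyflavone | Oc1c(OCOCC[Si](C)(C)C)cc(O)c2c(=O)c(OCOCC[Si](C)(C)C)c(-c3ccc(OCC=C(C)C)cc3)oc12 | intermediate
15 | 5-hydroxy-8-methoxy-3,7-bis(SEM-oxy)-4'-prenyloxyflavone | COc1c(OCOCC[Si](C)(C)C)cc(O)c2c(=O)c(OCOCC[Si](C)(C)C)c(-c3ccc(OCC=C(C)C)cc3)oc12 | intermediate
16 | 3,5,7-trihydroxy-8-methoxy-4'-prenyloxyflavone (achiral) | COc1c(O)cc(O)c2c(=O)c(O)c(-c3ccc(OCC=C(C)C)cc3)oc12 | target

Total step count: 10
Longest linear sequence: 8 (steps 3–10 from 5; equally steps 1, 2 and 5–10 from 1)

Steps most likely to fail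

1. Step 8.
What may go wrong: the electrogenerated acylquinone may be lost to intermolecular capture or oligomerisation. The electron-rich C3 enol may reduce the quinone internally instead of adding to it. Part of the substrate may condense through the 5-OH before it reaches the anode.
Fallback: known quinone chemistry, done as separate operations.
- Setting out from 11, Ag2O/Na2SO4 in CH2Cl2 at 0 °C should give 12 in the absence of base.
- One equivalent of 2,4,6-collidinium chloride (or ethereal HCl at −40 °C) is then added. Hydrochlorination of a 2-acylquinone takes place at the ring carbon next to the acyl group and should give the 8a-chloro hydroquinone diketone F1.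
- A second Ag2O oxidation gives the chloro-acylquinone F2.
- With NaOAc in MeCN the enolate oxygen displaces chloride by addition–elimination. This is the closure used to fuse oxygen rings onto chloroquinones with 1,3-dicarbonyls, and it is irreversible because chloride leaves.
- The product is 13, and the dithionite wash brings the route back at 14.

2. Step 5.
What may go wrong: the ortho silyl group may migrate from the phenolic oxygen to the new benzylic alkoxide. Retro-aldol cleavage may occur on work-up. Addition to the hindered, electron-rich aldehyde may be sluggish.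
Fallback: acylation in place of aldol plus oxidation.
- Setting out from 7, Pinnick oxidation (NaClO2, NaH2PO4, 2-methyl-2-butene, t-BuOH/H2O) should give the benzoic acid F3.
- CDI in THF converts it into the acyl imidazole F4.
- F4 is added to two equivalents of enolate 8 (THF, −78 to 0 °C) in a Claisen-type C-acylation.
- No benzylic alkoxide is ever formed, and the route is rejoined at 10, bypassing 9 and step 6.

3. Step 7.
What may go wrong: material may be lost while the free hydroquinone is handled, through hemiketalisation and dehydration via the 5-OH, air oxidation, or base-induced cleavage of the diketone.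
Fallback: the free hydroquinone is not released at all.
- Setting out from 10, the bis-silyl ether is electrolysed directly. Anodic oxidation of hydroquinone bis-silyl ethers to quinones is known.
- Conditions: carbon anode, LiClO4/MeCN with a few equivalents of water and the lutidine buffer, at a controlled potential expected to lie well above that of 11 but still below that of ring B and the alkene.
- Both silyl groups leave during the oxidation and the route is rejoined at 12 inside the cell of step 8.
- This fallback makes no compound outside the list (F0).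

Further compounds
F1 | step 8 | 1-[2-chloro-3,6-dihydroxy-4-(SEM-oxy)phenyl]-3-(4-prenyloxyphenyl)-2-(SEM-oxy)propane-1,3-dione | O=C(c1c(Cl)c(O)c(OCOCC[Si](C)(C)C)cc1O)C(OCOCC[Si](C)(C)C)C(=O)c1ccc(OCC=C(C)C)cc1
F2 | step 8 | 3-chloro-2-[3-oxo-3-(4-prenyloxyphenyl)-2-(SEM-oxy)propanoyl]-5-(SEM-oxy)-1,4-benzoquinone | O=C(C1=C(Cl)C(=O)C(OCOCC[Si](C)(C)C)=CC1=O)C(OCOCC[Si](C)(C)C)C(=O)c1ccc(OCC=C(C)C)cc1
F3 | step 5 | 2,5-bis(TBS-oxy)-4-(SEM-oxy)benzoic acid | O=C(O)c1cc(O[Si](C)(C)C(C)(C)C)c(OCOCC[Si](C)(C)C)cc1O[Si](C)(C)C(C)(C)C
F4 | step 5 | 1-[2,5-bis(TBS-oxy)-4-(SEM-oxy)benzoyl]imidazole | O=C(n1ccnc1)c1cc(O[Si](C)(C)C(C)(C)C)c(OCOCC[Si](C)(C)C)cc1O[Si](C)(C)C(C)(C)C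
F0 | step 7 | none | none
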